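**Retrosynthetic overview**

1. Target 10 ⇐ MOM ether 9: the last operation only frees the 5‑OH of the chromene.
2. 9 ⇐ dimer 6 + prenal 7: the 2H‑pyran ring is cut at O1–C2 and C4–C4a (retro oxa‑6π, retro‑Knoevenagel). Enabling feature: in the phloroglucinol ring of 6 (C1 propanoyl, O2–H, C3 bridge, O4–MOM, C5–H, O6–H) the one remaining aromatic C–H (C5) and the free hydroxyl beside it (O6–H) are the enol carbon and oxygen of a masked cyclohexane‑1,3‑dione. This C,O‑binucleophile matches the 1,3‑dielectrophile prenal, and because O4 is capped only O6 can close the ring.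
3. 6 ⇐ Mannich base 3 (latent methylidene trione 5) + 4: the ArC3–CH2 bond. Compound 4 is C2v‑symmetric, so its two C–H/O–H pairs are equivalent; one takes the bridge, the other the pyran ring.
4. 3 ⇐ 2 ⇐ 1 and 4 ⇐ 1: both carbocycles come from flopropione; the filicinic ring arises by dearomative gem‑dimethylation.
5. Ring order: both six‑membered carbocycles are present from 1 (one dearomatized in step 1); the pyran ring is the only ring built and the last one closed (step 5).

Key step: step 5

Remark: the target has no stereogenic centre and no stereogenic double bond (the ring alkene is cis by constraint), so it is achiral and no step has to control configuration. It is handled as the enol tautomer drawn.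

**Step 1**
Reactants: 1 flopropione, 1-(2,4,6-trihydroxyphenyl)propan-1-one
Product: 2 propionylfilicinic acid (3,5-dihydroxy-4,4-dimethyl-2-propanoylcyclohexa-2,5-dien-1-one)
Conditions: NaOMe (4 equiv), MeI (2.2 equiv), MeOH, 0 °C → rt; dil. HCl work-up
Reagents that add atoms: iodomethane, CI
Why: Alkylative dearomatization of the acylphloroglucinol polyanion by double C‑methylation at one ring carbon should give the gem‑dimethyl vinylogous acid, because the protic medium favours C‑ over O‑alkylation and the stabilized filicinate anion formed is less nucleophilic than its precursors.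

**Step 2**
Reactants: 2 propionylfilicinic acid
Product: 3 Mannich base (betaine) 2-[(dimethylamino)methyl]-3,5-dihydroxy-4,4-dimethyl-6-propanoylcyclohexa-2,5-dien-1-one
Conditions: Me2N+=CH2 I− (1.1 equiv), Et3N (1.0 equiv), CH2Cl2, 0 °C → rt
Reagents that add atoms: Eschenmoser's salt (N,N-dimethylmethyleneiminium iodide), C=[N+](C)C.[I-]
Why: Mannich aminomethylation of the β‑triketone enolate at its only ring C–H should be fast with the preformed iminium salt, and this avoids free formaldehyde, which would give the methylene‑bis(filicinic acid).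

**Step 3**
Reactants: 1 flopropione
Product: 4 1-[2,6-dihydroxy-4-(methoxymethoxy)phenyl]propan-1-one
Conditions: MOMCl (1.05 equiv), i-Pr2NEt (1.2 equiv), CH2Cl2, 0 °C
Reagents that add atoms: chloromethyl methyl ether, COCCl
Why: Selective O‑alkylation (acetal formation) should occur at the para hydroxyl, which is the most acidic and the only one not hydrogen‑bonded to or flanked by the ketone, leaving a C2v‑symmetric diol.

**Step 4**
Reactants: 3 Mannich base; 4 1-[2,6-dihydroxy-4-(methoxymethoxy)phenyl]propan-1-one (2.5 equiv)
Product: 6 methylene-bridged dimer 2-{[2,4-dihydroxy-6-(methoxymethoxy)-3-propanoylphenyl]methyl}-3,5-dihydroxy-4,4-dimethyl-6-propanoylcyclohexa-2,5-dien-1-one, via methylidene trione 5 (not isolated)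
Conditions: 3 added in portions to 4, MeCN, 60 °C; 1 M HCl work-up
Reagents that add atoms: none
Why: E1cB loss of dimethylamine from the betaine unmasks the 2‑methylidene‑1,3‑dione 5 (Mannich base as latent enone), which the phenoxide of 4 should trap through C3 in a Friedel–Crafts‑type Michael addition; the two ring C–H positions of 4 are equivalent, so only mono‑ versus bis‑alkylation needs control, and the excess of 4 provides it.

**Step 5**
Reactants: 6 methylene-bridged dimer; 7 3-methylbut-2-enal (prenal, 3 equiv)
Product: 9 MOM-protected chromene dimer 2-{[7-hydroxy-5-(methoxymethoxy)-2,2-dimethyl-8-propanoyl-2H-chromen-6-yl]methyl}-3,5-dihydroxy-4,4-dimethyl-6-propanoylcyclohexa-2,5-dien-1-one, via oxatriene 8 (not isolated)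
Conditions: ethylenediammonium diacetate (EDDA, 0.3 equiv), toluene/THF, 80 °C
Reagents that add atoms: none
Why: The amine condenses with prenal to an α,β‑unsaturated iminium ion, which is attacked by C5 of the phloroglucinol ring of 6; loss of the amine (overall loss of water) gives the o‑quinone methide (1‑oxatriene) 8, whose O6=C6–C5=CH–CH=CMe2 array closes by thermal disrotatory oxa‑6π electrocyclization and restores aromaticity. The closest known reaction type is the Knoevenagel/oxa‑6π formal [3+3] chromenylation of acylphloroglucinols and cyclic 1,3‑diones with enals under EDDA or pyridine. One ring is closed, the 2H‑pyran: its C4–C4a bond forms first in the intermolecular condensation, and its O1–C2 bond forms in the ring‑closing 6π electrocyclization. No stereocentre is created, since C2 carries two methyl groups and the C3=C4 alkene is cis by ring constraint. The step needs O6 rather than O4 to close and only C5 to react: the MOM ether on O4 leaves O6–H as the sole free hydroxyl next to C5, and the filicinic ring has no C–H, so it can add to the iminium ion only reversibly. The unproductive alkene geometry of 8 should equilibrate through reversible amine addition, and the buffered, non‑alkaline medium should keep the methylene bridge from retro‑Michael exchange.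

**Step 6**
Reactants: 9 MOM-protected chromene dimer
Product: 10 target, 2-[(5,7-dihydroxy-2,2-dimethyl-8-propanoyl-2H-chromen-6-yl)methyl]-3,5-dihydroxy-4,4-dimethyl-6-propanoylcyclohexa-2,5-dien-1-one
Conditions: conc. HCl (cat.), MeOH/THF, 40 °C
Reagents that add atoms: none
Why: Acid‑catalysed acetal solvolysis of the aryl MOM ether should free the phenol under conditions that 2,2‑dimethylchromenes and enolized β‑triketones normally tolerate.

**Compound list**

1 | flopropione, 1-(2,4,6-trihydroxyphenyl)propan-1-one | CCC(=O)c1c(O)cc(O)cc1O | starting material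
2 | propionylfilicinic acid, 3,5-dihydroxy-4,4-dimethyl-2-propanoylcyclohexa-2,5-dien-1-one | CCC(=O)C1=C(O)C(C)(C)C(O)=CC1=O | intermediate
3 | 2-[(dimethylamino)methyl]-3,5-dihydroxy-4,4-dimethyl-6-propanoylcyclohexa-2,5-dien-1-one (Mannich base, betaine drawn neutral) | CCC(=O)C1=C(O)C(C)(C)C(O)=C(CN(C)C)C1=O | intermediate
4 | 1-[2,6-dihydroxy-4-(methoxymethoxy)phenyl]propan-1-one | CCC(=O)c1c(O)cc(OCOC)cc1O | intermediate
5 | 5-hydroxy-6,6-dimethyl-2-methylidene-4-propanoylcyclohex-4-ene-1,3-dione (not isolated) | CCC(=O)C1=C(O)C(C)(C)C(=O)C(=C)C1=O | intermediate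
6 | 2-{[2,4-dihydroxy-6-(methoxymethoxy)-3-propanoylphenyl]methyl}-3,5-dihydroxy-4,4-dimethyl-6-propanoylcyclohexa-2,5-dien-1-one | CCC(=O)C1=C(O)C(C)(C)C(O)=C(Cc2c(O)c(C(=O)CC)c(O)cc2OCOC)C1=O | intermediate
7 | 3-methylbut-2-enal (prenal) | CC(C)=CC=O | starting material
8 | o-quinone methide (1-oxatriene) from 6 and prenal, 3-methylbut-2-enylidene chain syn to the ring C=O (not isolated) | CCC(=O)C1=C(O)C(C)(C)C(O)=C(CC2=C(OCOC)/C(=C/C=C(C)C)C(=O)C(C(=O)CC)=C2O)C1=O | intermediate
9 | 2-{[7-hydroxy-5-(methoxymethoxy)-2,2-dimethyl-8-propanoyl-2H-chromen-6-yl]methyl}-3,5-dihydroxy-4,4-dimethyl-6-propanoylcyclohexa-2,5-dien-1-one | CCC(=O)C1=C(O)C(C)(C)C(O)=C(Cc2c(OCOC)c3c(c(C(=O)CC)c2O)OC(C)(C)C=C3)C1=O | intermediate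
10 | 2-[(5,7-dihydroxy-2,2-dimethyl-8-propanoyl-2H-chromen-6-yl)methyl]-3,5-dihydroxy-4,4-dimethyl-6-propanoylcyclohexa-2,5-dien-1-one | CCC(=O)C1=C(O)C(C)(C)C(O)=C(Cc2c(O)c3c(c(C(=O)CC)c2O)OC(C)(C)C=C3)C1=O | target

**Totals**

Total step count: 6. Longest linear sequence: 5 steps (steps 1, 2, 4, 5, 6).

**Steps most likely to fail**

Step 5. The risk is retro‑Michael scission and exchange of the methylene bridge under amine and heat, or slow condensation on the acidic, crowded dimer with prenal self‑condensation taking over. Fallback: the pyran ring is closed on the monomer before the bridge is made. Setting out from 4, condensation with one equivalent of 7 (EDDA, toluene, 80 °C) should give 1-[7-hydroxy-5-(methoxymethoxy)-2,2-dimethyl-2H-chromen-8-yl]propan-1-one F1 by the same Knoevenagel/oxa‑6π sequence. Its only remaining aromatic C–H (C6, between the 7‑OH and the 5‑OMOM) is then alkylated by the enone released from Mannich base 3 (MeCN, 60 °C), which returns to the route at 9.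

Step 4. The risk is self‑condensation of the Mannich base to the methylene‑bis(filicinic acid), or double alkylation of the symmetric arene. Fallback: the electrophile and nucleophile roles are exchanged. Setting out from 4, aminomethylation with one equivalent each of Eschenmoser's salt and Et3N (CH2Cl2, 0 °C → rt) should give the ortho‑hydroxybenzylamine 1-{3-[(dimethylamino)methyl]-2,6-dihydroxy-4-(methoxymethoxy)phenyl}propan-1-one F2. Heating F2 with filicinic acid 2 (dioxane, 90 °C) should expel dimethylamine to an aromatic o‑quinone methide, which 2 traps through its single nucleophilic C–H; 2 also protonates the amine. This returns to the route at 6.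

Step 6. The risk is acid‑induced damage during deprotection: addition to the electron‑rich chromene alkene, cyclodehydration between the rings, or bridge exchange. Fallback: a fluoride‑labile group replaces the acetal. Setting out from 1, silylation (TIPSCl, imidazole, DMF, 0 °C) should give 1-{2,6-dihydroxy-4-[(triisopropylsilyl)oxy]phenyl}propan-1-one F3. Coupling with 3 as in step 4 gives 2-{[2,4-dihydroxy-3-propanoyl-6-(triisopropylsilyloxy)phenyl]methyl}-3,5-dihydroxy-4,4-dimethyl-6-propanoylcyclohexa-2,5-dien-1-one F4. Chromenylation with 7 as in step 5 gives 2-{[7-hydroxy-2,2-dimethyl-8-propanoyl-5-(triisopropylsilyloxy)-2H-chromen-6-yl]methyl}-3,5-dihydroxy-4,4-dimethyl-6-propanoylcyclohexa-2,5-dien-1-one F5. Desilylation with TBAF/AcOH in THF at 0 °C then returns to the route at 10.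

**Further compounds**

F1 | step 5 | 1-[7-hydroxy-5-(methoxymethoxy)-2,2-dimethyl-2H-chromen-8-yl]propan-1-one | CCC(=O)c1c(O)cc(OCOC)c2C=CC(C)(C)Oc12
F2 | step 4 | 1-{3-[(dimethylamino)methyl]-2,6-dihydroxy-4-(methoxymethoxy)phenyl}propan-1-one | CCC(=O)c1c(O)cc(OCOC)c(CN(C)C)c1O
F3 | step 6 | 1-{2,6-dihydroxy-4-[(triisopropylsilyl)oxy]phenyl}propan-1-one | CCC(=O)c1c(O)cc(O[Si](C(C)C)(C(C)C)C(C)C)cc1O
F4 | step 6 | 2-{[2,4-dihydroxy-3-propanoyl-6-(triisopropylsilyloxy)phenyl]methyl}-3,5-dihydroxy-4,4-dimethyl-6-propanoylcyclohexa-2,5-dien-1-one | CCC(=O)C1=C(O)C(C)(C)C(O)=C(Cc2c(O)c(C(=O)CC)c(O)cc2O[Si](C(C)C)(C(C)C)C(C)C)C1=O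
F5 | step 6 | 2-{[7-hydroxy-2,2-dimethyl-8-propanoyl-5-(triisopropylsilyloxy)-2H-chromen-6-yl]methyl}-3,5-dihydroxy-4,4-dimethyl-6-propanoylcyclohexa-2,5-dien-1-one | CCC(=O)C1=C(O)C(C)(C)C(O)=C(Cc2c(O[Si](C(C)C)(C(C)C)C(C)C)c3c(c(C(=O)CC)c2O)OC(C)(C)C=C3)C1=O
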